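The route rests on cutting the O–C4 bond of the 3(2H)-furanone (ring O–C4=C5–C6(=O)–C7), the oxygen bridge that spans C4 and C7 of the ten-membered carbocycle C1–C10. This leaves an (E)-cyclodec-2-enone with a tertiary C7 hydroxyl α′ to the ketone, the trans-fused α-methylene lactone at C9/C10, the C1 methacrylate and a C2 silyl ether. The key step exploits the ten-membered ring, which holds the C7 oxygen over C4: one palladium-mediated oxidative etherification closes the furanone and restores C4=C5 without touching a stereocentre. The macrocycle comes from a citramalate-derived bromomethyl butenolide and an aldol-derived iodoalkenyl aldehyde by zinc allylation and chromium-mediated closure at C5–C6.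

Key step: step 20

Remarks
- Numbering: ring carbons C1 (CH–O-methacrylate), C2 (CH–OH), C3 (CH–CH3), C4 (O–C=), C5 (=CH), C6 (C=O), C7 (C(CH3)–O), C8 (CH2), C9 (lactone O–CH), C10 (lactone CH); C11 lactone α-carbon, C12 lactone carbonyl, C13 exocyclic methylene.
- Structure check: 31 and 32 carry the configuration of 33 at all six centres (1S,2S,7R,9S,10R; C3 is S in 32 and 33 and R in 31 by CIP ranking only), and the E geometry of C4=C5 in 31 matches the furanone. Nothing had to be corrected.
- Design choice: the ring is not closed by alkene metathesis, because a ruthenium carbene at C4 would close a six-membered ring onto the C11=C13 methylene. The methylene lactone is instead made early by allylation, and the ring is closed at C5–C6 from an (E)-iodoalkene, which also fixes the enone geometry.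
- Assumptions: alkyne 3 and imide 13 are purchased. The C6 carbinol formed in step 18 is carried as both epimers, since step 19 removes this centre.

Step 1
Reactants: 1 (R)-citramalic acid
Product: 2 2-[(4R)-2,2,4-trimethyl-5-oxo-1,3-dioxolan-4-yl]acetic acid
Conditions: 2,2-dimethoxypropane, TsOH·H2O (cat.), CH2Cl2, rt
Reagents that add atoms: 2,2-dimethoxypropane, COC(C)(C)OC
Why: Acid-catalysed acetal exchange ties the α-hydroxy acid unit (C7–OH and the C6 carboxyl) into the favoured five-membered 1,3-dioxolan-4-one and leaves the C9 carboxyl free, without involving the quaternary centre C7.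

Step 2
Reactants: 2 2-[(4R)-2,2,4-trimethyl-5-oxo-1,3-dioxolan-4-yl]acetic acid; 3 1-methoxy-4-[(prop-2-yn-1-yloxy)methyl]benzene
Product: 5 (5R)-5-{5-[(4-methoxybenzyl)oxy]-2-oxopent-3-yn-1-yl}-2,2,5-trimethyl-1,3-dioxolan-4-one, via acid chloride 4 (not isolated)
Conditions: (COCl)2, DMF (cat.), CH2Cl2, 0 °C → rt, evaporate; then 3, PdCl2(PPh3)2 (2 mol%), CuI (4 mol%), Et3N (1.1 equiv), THF, rt
Reagents that add atoms: none
Why: Acyl chloride formation followed by the acyl Sonogashira coupling (copper acetylide onto an acylpalladium species) gives the ynone under nearly neutral conditions, so that the β-oxygen at C7 should not be eliminated.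

Step 3
Reactants: 5 (5R)-5-{5-[(4-methoxybenzyl)oxy]-2-oxopent-3-yn-1-yl}-2,2,5-trimethyl-1,3-dioxolan-4-one
Product: 6 (5R)-5-{(2S)-2-hydroxy-5-[(4-methoxybenzyl)oxy]pent-3-yn-1-yl}-2,2,5-trimethyl-1,3-dioxolan-4-one
Conditions: Ru[(S,S)-TsDPEN](p-cymene) (1 mol%), iPrOH, rt
Reagents that add atoms: none
Why: Noyori asymmetric transfer hydrogenation sets C9 (S) under catalyst control, the (S,S)-catalyst distinguishing the alkynyl from the alkyl flank in the sense established for alkyl alkynyl ketones; any exchange of the new carbinol with the dioxolanone carbonyl is harmless because step 4 reduces both forms to the same triol.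

Step 4
Reactants: 6 (5R)-5-{(2S)-2-hydroxy-5-[(4-methoxybenzyl)oxy]pent-3-yn-1-yl}-2,2,5-trimethyl-1,3-dioxolan-4-one
Product: 8 (2R,4S,5Z)-6-iodo-7-[(4-methoxybenzyl)oxy]-2-methylhept-5-ene-1,2,4-triol, via alkenylaluminate 7 (not isolated)
Conditions: NaAlH2(OCH2CH2OMe)2 (5 equiv), THF, −20 → 0 °C; then I2, THF, −78 → −20 °C; aq. Rochelle salt
Reagents that add atoms: iodine, II
Why: Hydroxyl-directed trans-hydroalumination of the propargylic alcohol places aluminium on the distal carbon C11 in a five-membered alkoxyaluminate, and iodinolysis with retention gives the (Z)-iodoalkene with iodine cis to C9, while the same hydride reduces the dioxolanone to the C6/C7 diol; the low temperature guards against loss of the C13 ether to an allene.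

Step 5
Reactants: 8 (2R,4S,5Z)-6-iodo-7-[(4-methoxybenzyl)oxy]-2-methylhept-5-ene-1,2,4-triol
Product: 9 (5S)-5-[(2R)-2,3-dihydroxy-2-methylpropyl]-3-{[(4-methoxybenzyl)oxy]methyl}furan-2(5H)-one
Conditions: PdCl2(PPh3)2 (5 mol%), CO (1 atm), Et3N, THF, 40 °C
Reagents that add atoms: carbon monoxide, [C-]#[O+]
Why: Palladium-catalysed carbonylative lactonisation: zerovalent palladium inserts into the C–I bond, CO insertion gives an acylpalladium species, and the cis-disposed C9 hydroxyl, the only one that can close a five-membered ring, captures it to form the butenolide.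

Step 6
Reactants: 9 (5S)-5-[(2R)-2,3-dihydroxy-2-methylpropyl]-3-{[(4-methoxybenzyl)oxy]methyl}furan-2(5H)-one
Product: 10 (5S)-5-{(2R)-2-hydroxy-2-methyl-3-[(triethylsilyl)oxy]propyl}-3-{[(4-methoxybenzyl)oxy]methyl}furan-2(5H)-one
Conditions: Et3SiCl (1.05 equiv), imidazole, CH2Cl2, −20 °C
Reagents that add atoms: chlorotriethylsilane, CC[Si](Cl)(CC)CC
Why: Silyl ether formation is selective for the primary C6 hydroxyl because the tertiary C7 hydroxyl is too hindered to react with the chlorosilane under these conditions.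

Step 7
Reactants: 10 (5S)-5-{(2R)-2-hydroxy-2-methyl-3-[(triethylsilyl)oxy]propyl}-3-{[(4-methoxybenzyl)oxy]methyl}furan-2(5H)-one
Product: 11 (5S)-3-(hydroxymethyl)-5-{(2R)-2-hydroxy-2-methyl-3-[(triethylsilyl)oxy]propyl}furan-2(5H)-one
Conditions: DDQ (1.3 equiv), CH2Cl2/pH 7 buffer (10:1), 0 °C
Reagents that add atoms: none
Why: Oxidative cleavage of the p-methoxybenzyl ether by DDQ (hydride abstraction, then hydrolysis of the oxocarbenium ion) frees the C13 hydroxyl, no other hydroxyl being close enough to trap the cation as an acetal, and the silyl ether should survive the buffered medium.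

Step 8
Reactants: 11 (5S)-3-(hydroxymethyl)-5-{(2R)-2-hydroxy-2-methyl-3-[(triethylsilyl)oxy]propyl}furan-2(5H)-one
Product: 12 (5S)-3-(bromomethyl)-5-{(2R)-2-hydroxy-2-methyl-3-[(triethylsilyl)oxy]propyl}furan-2(5H)-one
Conditions: CBr4, PPh3, CH2Cl2, −20 → 0 °C
Reagents that add atoms: tetrabromomethane, BrC(Br)(Br)Br
Why: Appel bromination converts the primary allylic alcohol through its alkoxyphosphonium ion, whereas the tertiary C7 hydroxyl does not react at this temperature; the bromide is used at once.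

Step 9
Reactants: 13 (4S)-4-benzyl-3-propanoyl-1,3-oxazolidin-2-one; 14 3-methylbut-2-enal
Product: 16 (4S)-4-benzyl-3-[(2S,3R)-3-hydroxy-2,5-dimethylhex-4-enoyl]-1,3-oxazolidin-2-one, via boron enolate 15 (not isolated)
Conditions: Bu2BOTf, iPr2NEt, CH2Cl2, 0 °C; then 14, −78 → 0 °C; H2O2, MeOH, pH 7 buffer
Reagents that add atoms: none
Why: Evans syn aldol reaction: the Z boron enolate reacts through a Zimmerman–Traxler chair on the enolate face left open by the benzyl group of the auxiliary, which sets C3 (S in 16) and C2 (R in 16) in the required syn relation.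

Step 10
Reactants: 16 (4S)-4-benzyl-3-[(2S,3R)-3-hydroxy-2,5-dimethylhex-4-enoyl]-1,3-oxazolidin-2-one
Product: 17 (4S)-4-benzyl-3-[(2S,3R)-2,5-dimethyl-3-(triethylsilyloxy)hex-4-enoyl]-1,3-oxazolidin-2-one
Conditions: Et3SiOTf, 2,6-lutidine, CH2Cl2, −78 → 0 °C
Reagents that add atoms: triethylsilyl trifluoromethanesulfonate, CC[Si](CC)(CC)OS(=O)(=O)C(F)(F)F
Why: Silylation of the secondary carbinol with the silyl triflate and a hindered base installs the C2 protecting group that is kept until the last step and prevents retro-aldol cleavage.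

Step 11
Reactants: 17 (4S)-4-benzyl-3-[(2S,3R)-2,5-dimethyl-3-(triethylsilyloxy)hex-4-enoyl]-1,3-oxazolidin-2-one
Product: 18 (2R,3R)-2,5-dimethyl-3-(triethylsilyloxy)hex-4-en-1-ol
Conditions: LiBH4, MeOH (1 equiv), THF, 0 °C
Reagents that add atoms: none
Why: Reductive removal of the auxiliary: borohydride attacks the more electrophilic exocyclic imide carbonyl and gives the primary alcohol without epimerising C3.

Step 12
Reactants: 18 (2R,3R)-2,5-dimethyl-3-(triethylsilyloxy)hex-4-en-1-ol
Product: 19 (2S,3R)-2,5-dimethyl-3-(triethylsilyloxy)hex-4-enal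
Conditions: Dess–Martin periodinane, NaHCO3, CH2Cl2, 0 °C → rt
Reagents that add atoms: none
Why: Dess–Martin oxidation under buffered, non-basic conditions gives the α-branched aldehyde without epimerisation; it is used without storage.

Step 13
Reactants: 19 (2S,3R)-2,5-dimethyl-3-(triethylsilyloxy)hex-4-enal
Product: 20 triethyl{[(1E,3R,4S)-1-iodo-3,6-dimethylhepta-1,5-dien-4-yl]oxy}silane
Conditions: CrCl2 (6 equiv), CHI3 (2 equiv), THF, 0 °C → rt
Reagents that add atoms: iodoform, IC(I)I
Why: Takai olefination: the geminal dichromium reagent from CHI3 adds to the aldehyde and eliminates to the (E)-iodoalkene, a non-basic process that leaves C3 intact and supplies C5.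

Step 14
Reactants: 20 triethyl{[(1E,3R,4S)-1-iodo-3,6-dimethylhepta-1,5-dien-4-yl]oxy}silane
Product: 22 (2S,3R,4E)-5-iodo-3-methyl-2-(triethylsilyloxy)pent-4-enal, via ozonide 21 (not isolated)
Conditions: O3, CH2Cl2, −78 °C (Sudan Red 7B end point); then PPh3, −78 °C → rt
Reagents that add atoms: ozone, [O-][O+]=O
Why: Ozonolysis with reductive work-up cleaves the electron-rich trisubstituted alkene, which should react with ozone much faster than the halogen-deactivated iodoalkene, and so unveils the C1 aldehyde last.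

Step 15
Reactants: 12 (5S)-3-(bromomethyl)-5-{(2R)-2-hydroxy-2-methyl-3-[(triethylsilyl)oxy]propyl}furan-2(5H)-one; 22 (2S,3R,4E)-5-iodo-3-methyl-2-(triethylsilyloxy)pent-4-enal
Product: 24 (4S,5S)-4-[(1S,2S,3R,4E)-1-hydroxy-5-iodo-3-methyl-2-(triethylsilyloxy)pent-4-en-1-yl]-5-{(2R)-2-hydroxy-2-methyl-3-[(triethylsilyl)oxy]propyl}-3-methylideneoxolan-2-one, via allylzinc bromide 23 (not isolated)
Conditions: Zn dust (activated), THF/sat. aq. NH4Cl (5:1), 0 °C → rt
Reagents that add atoms: none
Why: Barbier-type zinc allylation: the allylzinc reagent adds through its γ-carbon C10 in a chair transition state on the butenolide face anti to the C9 side chain, which sets C10 trans to C9 and, because the ring locks the C9 substituent in the E position of the allyl unit, the anti relation between C10 and the new carbinol C1 (1S), and it creates the exocyclic methylene at the same time.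

Step 16
Reactants: 24 (4S,5S)-4-[(1S,2S,3R,4E)-1-hydroxy-5-iodo-3-methyl-2-(triethylsilyloxy)pent-4-en-1-yl]-5-{(2R)-2-hydroxy-2-methyl-3-[(triethylsilyl)oxy]propyl}-3-methylideneoxolan-2-one; 25 methacrylic anhydride
Product: 26 (1S,2S,3R,4E)-1-{(2S,3R)-2-[(2R)-2-hydroxy-2-methyl-3-(triethylsilyloxy)propyl]-4-methylidene-5-oxooxolan-3-yl}-5-iodo-3-methyl-2-(triethylsilyloxy)pent-4-en-1-yl 2-methylprop-2-enoate
Conditions: 25 (2 equiv), DMAP (0.2 equiv), Et3N, CH2Cl2, 0 °C → rt
Reagents that add atoms: none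
Why: DMAP-catalysed acylation esterifies the secondary C1 hydroxyl, the tertiary C7 hydroxyl being inert under these conditions, and the ester also blocks migration of the lactone from O9 to O1.

Step 17
Reactants: 26 (1S,2S,3R,4E)-1-{(2S,3R)-2-[(2R)-2-hydroxy-2-methyl-3-(triethylsilyloxy)propyl]-4-methylidene-5-oxooxolan-3-yl}-5-iodo-3-methyl-2-(triethylsilyloxy)pent-4-en-1-yl 2-methylprop-2-enoate
Product: 28 (1S,2S,3R,4E)-1-{(2S,3R)-2-[(2R)-2-hydroxy-2-methyl-3-oxopropyl]-4-methylidene-5-oxooxolan-3-yl}-5-iodo-3-methyl-2-(triethylsilyloxy)pent-4-en-1-yl 2-methylprop-2-enoate, via alkoxysulfonium chloride 27 (not isolated)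
Conditions: (COCl)2, DMSO, CH2Cl2, −78 → −30 °C; then Et3N, −78 → 0 °C
Reagents that add atoms: none
Why: Under Swern conditions the primary triethylsilyl ether is cleaved by the chlorosulfonium reagent and oxidised in the same flask to the aldehyde, whereas the hindered secondary silyl ether at C2 and the tertiary hydroxyl should be left alone.

Step 18
Reactants: 28 (1S,2S,3R,4E)-1-{(2S,3R)-2-[(2R)-2-hydroxy-2-methyl-3-oxopropyl]-4-methylidene-5-oxooxolan-3-yl}-5-iodo-3-methyl-2-(triethylsilyloxy)pent-4-en-1-yl 2-methylprop-2-enoate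
Product: 30 (3aR,4S,5S,6R,7E,9RS,10R,11aS)-9,10-dihydroxy-6,10-dimethyl-3-methylidene-2-oxo-5-(triethylsilyloxy)-2,3,3a,4,5,6,9,10,11,11a-decahydrocyclodeca[b]furan-4-yl 2-methylprop-2-enoate, via alkenylchromium dichloride 29 (not isolated)
Conditions: CrCl2 (10 equiv), NiCl2 (0.1 equiv), DMSO, rt, 2 mM (slow addition of 28)
Reagents that add atoms: none
Why: Nozaki–Hiyama–Kishi reaction: nickel-catalysed activation of the C–I bond and transmetalation give an alkenylchromium species (trivalent chromium) that adds chemoselectively to the aldehyde at high dilution, closing the ten-membered ring at C5–C6 with the E geometry retained; the C6 carbinol forms without control and is removed in step 19.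

Step 19
Reactants: 30 (3aR,4S,5S,6R,7E,9RS,10R,11aS)-9,10-dihydroxy-6,10-dimethyl-3-methylidene-2-oxo-5-(triethylsilyloxy)-2,3,3a,4,5,6,9,10,11,11a-decahydrocyclodeca[b]furan-4-yl 2-methylprop-2-enoate
Product: 31 (3aR,4S,5S,6R,7E,10R,11aS)-10-hydroxy-6,10-dimethyl-3-methylidene-2,9-dioxo-5-(triethylsilyloxy)-2,3,3a,4,5,6,9,10,11,11a-decahydrocyclodeca[b]furan-4-yl 2-methylprop-2-enoate
Conditions: Dess–Martin periodinane, NaHCO3, CH2Cl2, 0 °C
Reagents that add atoms: none
Why: Dess–Martin oxidation converts the secondary allylic carbinol into the enone and cannot oxidise the tertiary C7 hydroxyl, so both C6 epimers should converge on the α′-hydroxy (E)-enone.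

Step 20
Reactants: 31 (3aR,4S,5S,6R,7E,10R,11aS)-10-hydroxy-6,10-dimethyl-3-methylidene-2,9-dioxo-5-(triethylsilyloxy)-2,3,3a,4,5,6,9,10,11,11a-decahydrocyclodeca[b]furan-4-yl 2-methylprop-2-enoate
Product: 32 C2 triethylsilyl ether of the target (3(2H)-furanone bridged from C4 to C7 across the ten-membered ring)
Conditions: PdCl2(MeCN)2 (10 mol%), CuCl (10 mol%), Na2HPO4, O2 (1 atm), DME, 50 °C
Reagents that add atoms: none
Why: Divalent palladium coordinates the C4=C5 bond of the ring enone, the C7 hydroxyl adds at C4 anti to the metal (oxypalladation), and syn β-hydride elimination of H4 from the C5-bound palladium enolate re-forms C4=C5 as the enol ether of the 3(2H)-furanone, after which CuCl and O2 return zerovalent palladium to the divalent state. The closest known reaction type is the Wacker-type oxidative cyclisation of acyclic α′-hydroxy enones to 3(2H)-furanones, applied here across a ring. The one ring closed is the five-membered O–C4–C5–C6–C7 ring, formed in a 5-endo-trig, transannular mode that turns the cyclodecenone into an 11-oxabicyclo[6.2.1]undecene. No stereocentre is created: C4 is sp3 only in the palladium intermediate, where the cis bridge fixes it, and it returns to sp2. The step needs chemoselectivity for the ring enone over the methacrylate and the methylene lactone; this is secured by the C7 hydroxyl, which sits α′ to the ketone and is held over C4 by the ten-membered ring, whereas the two 1,1-disubstituted acrylate-type alkenes have no internal nucleophile and bind palladium poorly. The Na2HPO4 buffer keeps the medium neutral so that the C2 silyl ether should survive.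

Step 21
Reactants: 32 C2 triethylsilyl ether of the target
Product: 33 CNP0195404.1
Conditions: HF·pyridine, pyridine, THF, 0 °C → rt
Reagents that add atoms: none
Why: Fluoride-mediated desilylation under buffered, weakly acidic conditions frees the C2 hydroxyl and should spare the methacrylate (no base-induced acyl migration), the methylene lactone and the furanone.

Compound list
1 | (R)-citramalic acid | C[C@@](O)(CC(=O)O)C(=O)O | starting material
2 | 2-[(4R)-2,2,4-trimethyl-5-oxo-1,3-dioxolan-4-yl]acetic acid | C[C@]1(CC(=O)O)OC(C)(C)OC1=O | intermediate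
3 | 1-methoxy-4-[(prop-2-yn-1-yloxy)methyl]benzene | C#CCOCc1ccc(OC)cc1 | starting material
4 | 2-[(4R)-2,2,4-trimethyl-5-oxo-1,3-dioxolan-4-yl]acetyl chloride | C[C@]1(CC(=O)Cl)OC(C)(C)OC1=O | intermediate (not isolated)
5 | (5R)-5-{5-[(4-methoxybenzyl)oxy]-2-oxopent-3-yn-1-yl}-2,2,5-trimethyl-1,3-dioxolan-4-one | COc1ccc(COCC#CC(=O)C[C@@]2(C)OC(C)(C)OC2=O)cc1 | intermediate
6 | (5R)-5-{(2S)-2-hydroxy-5-[(4-methoxybenzyl)oxy]pent-3-yn-1-yl}-2,2,5-trimethyl-1,3-dioxolan-4-one | COc1ccc(COCC#C[C@@H](O)C[C@@]2(C)OC(C)(C)OC2=O)cc1 | intermediate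
7 | cyclic alkenyl(alkoxy)aluminate leading to 8 (Al bound to C11 and O9; C6 and C7 oxygens drawn as sodium alkoxides) | [Na+].[Na+].[Na+].COc1ccc(COCC2=C[C@H](C[C@@](C)([O-])C[O-])O[Al-]2(OCCOC)OCCOC)cc1 | intermediate (not isolated)
8 | (2R,4S,5Z)-6-iodo-7-[(4-methoxybenzyl)oxy]-2-methylhept-5-ene-1,2,4-triol | COc1ccc(COC/C(I)=C/[C@@H](O)C[C@@](C)(O)CO)cc1 | intermediate
9 | (5S)-5-[(2R)-2,3-dihydroxy-2-methylpropyl]-3-{[(4-methoxybenzyl)oxy]methyl}furan-2(5H)-one | COc1ccc(COCC2=C[C@H](C[C@@](C)(O)CO)OC2=O)cc1 | intermediate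
10 | (5S)-5-{(2R)-2-hydroxy-2-methyl-3-[(triethylsilyl)oxy]propyl}-3-{[(4-methoxybenzyl)oxy]methyl}furan-2(5H)-one | COc1ccc(COCC2=C[C@H](C[C@@](C)(O)CO[Si](CC)(CC)CC)OC2=O)cc1 | intermediate
11 | (5S)-3-(hydroxymethyl)-5-{(2R)-2-hydroxy-2-methyl-3-[(triethylsilyl)oxy]propyl}furan-2(5H)-one | OCC1=C[C@H](C[C@@](C)(O)CO[Si](CC)(CC)CC)OC1=O | intermediate
12 | (5S)-3-(bromomethyl)-5-{(2R)-2-hydroxy-2-methyl-3-[(triethylsilyl)oxy]propyl}furan-2(5H)-one | BrCC1=C[C@H](C[C@@](C)(O)CO[Si](CC)(CC)CC)OC1=O | intermediate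
13 | (4S)-4-benzyl-3-propanoyl-1,3-oxazolidin-2-one | CCC(=O)N1[C@@H](Cc2ccccc2)COC1=O | starting material
14 | 3-methylbut-2-enal | CC(C)=CC=O | starting material
15 | (Z)-dibutylboron enolate of 13 | C/C=C(\OB(CCCC)CCCC)N1[C@@H](Cc2ccccc2)COC1=O | intermediate (not isolated)
16 | (4S)-4-benzyl-3-[(2S,3R)-3-hydroxy-2,5-dimethylhex-4-enoyl]-1,3-oxazolidin-2-one | CC(C)=C[C@@H](O)[C@H](C)C(=O)N1[C@@H](Cc2ccccc2)COC1=O | intermediate
17 | (4S)-4-benzyl-3-[(2S,3R)-2,5-dimethyl-3-(triethylsilyloxy)hex-4-enoyl]-1,3-oxazolidin-2-one | CC(C)=C[C@@H](O[Si](CC)(CC)CC)[C@H](C)C(=O)N1[C@@H](Cc2ccccc2)COC1=O | intermediate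
18 | (2R,3R)-2,5-dimethyl-3-(triethylsilyloxy)hex-4-en-1-ol | CC(C)=C[C@@H](O[Si](CC)(CC)CC)[C@H](C)CO | intermediate
19 | (2S,3R)-2,5-dimethyl-3-(triethylsilyloxy)hex-4-enal | CC(C)=C[C@@H](O[Si](CC)(CC)CC)[C@H](C)C=O | intermediate
20 | triethyl{[(1E,3R,4S)-1-iodo-3,6-dimethylhepta-1,5-dien-4-yl]oxy}silane | CC(C)=C[C@@H](O[Si](CC)(CC)CC)[C@H](C)/C=C/I | intermediate
21 | ozonide (3,3-dimethyl-1,2,4-trioxolane) of the trisubstituted alkene of 20, both epimers at the ring CH | CC1(C)OOC(O1)[C@@H](O[Si](CC)(CC)CC)[C@H](C)/C=C/I | intermediate (not isolated)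
22 | (2S,3R,4E)-5-iodo-3-methyl-2-(triethylsilyloxy)pent-4-enal | O=C[C@@H](O[Si](CC)(CC)CC)[C@H](C)/C=C/I | intermediate
23 | allylzinc bromide formed from 12 (zinc on C13) | Br[Zn]CC1=C[C@H](C[C@@](C)(O)CO[Si](CC)(CC)CC)OC1=O | intermediate (not isolated)
24 | (4S,5S)-4-[(1S,2S,3R,4E)-1-hydroxy-5-iodo-3-methyl-2-(triethylsilyloxy)pent-4-en-1-yl]-5-{(2R)-2-hydroxy-2-methyl-3-[(triethylsilyl)oxy]propyl}-3-methylideneoxolan-2-one | C=C1C(=O)O[C@@H](C[C@@](C)(O)CO[Si](CC)(CC)CC)[C@@H]1[C@H](O)[C@@H](O[Si](CC)(CC)CC)[C@H](C)/C=C/I | intermediate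
25 | methacrylic anhydride | C=C(C)C(=O)OC(=O)C(C)=C | starting material
26 | (1S,2S,3R,4E)-1-{(2S,3R)-2-[(2R)-2-hydroxy-2-methyl-3-(triethylsilyloxy)propyl]-4-methylidene-5-oxooxolan-3-yl}-5-iodo-3-methyl-2-(triethylsilyloxy)pent-4-en-1-yl 2-methylprop-2-enoate | C=C1C(=O)O[C@@H](C[C@@](C)(O)CO[Si](CC)(CC)CC)[C@@H]1[C@H](OC(=O)C(C)=C)[C@@H](O[Si](CC)(CC)CC)[C@H](C)/C=C/I | intermediate
27 | dimethyl(alkoxy)sulfonium chloride at O6 of desilylated 26 | C=C1C(=O)O[C@@H](C[C@@](C)(O)CO[S+](C)C)[C@@H]1[C@H](OC(=O)C(C)=C)[C@@H](O[Si](CC)(CC)CC)[C@H](C)/C=C/I.[Cl-] | intermediate (not isolated)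
28 | (1S,2S,3R,4E)-1-{(2S,3R)-2-[(2R)-2-hydroxy-2-methyl-3-oxopropyl]-4-methylidene-5-oxooxolan-3-yl}-5-iodo-3-methyl-2-(triethylsilyloxy)pent-4-en-1-yl 2-methylprop-2-enoate | C=C1C(=O)O[C@@H](C[C@@](C)(O)C=O)[C@@H]1[C@H](OC(=O)C(C)=C)[C@@H](O[Si](CC)(CC)CC)[C@H](C)/C=C/I | intermediate
29 | alkenylchromium dichloride formed from 28 (chromium on C5) | C=C1C(=O)O[C@@H](C[C@@](C)(O)C=O)[C@@H]1[C@H](OC(=O)C(C)=C)[C@@H](O[Si](CC)(CC)CC)[C@H](C)/C=C/[Cr](Cl)Cl | intermediate (not isolated)
30 | (3aR,4S,5S,6R,7E,9RS,10R,11aS)-9,10-dihydroxy-6,10-dimethyl-3-methylidene-2-oxo-5-(triethylsilyloxy)-2,3,3a,4,5,6,9,10,11,11a-decahydrocyclodeca[b]furan-4-yl 2-methylprop-2-enoate | C=C(C)C(=O)O[C@@H]1[C@@H](O[Si](CC)(CC)CC)[C@H](C)/C=C/C(O)[C@](C)(O)C[C@@H]2OC(=O)C(=C)[C@@H]12 | intermediate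
31 | (3aR,4S,5S,6R,7E,10R,11aS)-10-hydroxy-6,10-dimethyl-3-methylidene-2,9-dioxo-5-(triethylsilyloxy)-2,3,3a,4,5,6,9,10,11,11a-decahydrocyclodeca[b]furan-4-yl 2-methylprop-2-enoate (precursor of the key step) | C=C(C)C(=O)O[C@@H]1[C@@H](O[Si](CC)(CC)CC)[C@H](C)/C=C/C(=O)[C@](C)(O)C[C@@H]2OC(=O)C(=C)[C@@H]12 | intermediate
32 | C2 triethylsilyl ether of the target (product of the key step) | C=C(C)C(=O)O[C@@H]1[C@@H](O[Si](CC)(CC)CC)[C@H](C)C2=CC(=O)[C@@](C)(C[C@@H]3OC(=O)C(=C)[C@@H]13)O2 | intermediate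
33 | CNP0195404.1, (1S,2S,3S,7R,9S,10R) in the numbering used here | C=C(C)C(=O)O[C@@H]1[C@@H](O)[C@H](C)C2=CC(=O)[C@@](C)(C[C@@H]3OC(=O)C(=C)[C@@H]13)O2 | target

Total step count: 21 steps.
Longest linear sequence: 15 steps (steps 1–8 and 15–21, from 1); the aldehyde branch (steps 9–14) has 6 steps.

Steps most likely to fail

1. Step 20 (transannular oxidative etherification). The oxypalladation may be slow if the ring conformation keeps the C7 hydroxyl away from the palladium-bound C4=C5 bond, so that catalyst decay or attack at the acrylate-type alkenes takes over. The fallback sets out from 31 and comes back at 32, and separates C–O bond formation from dehydrogenation. Acid-catalysed transannular oxa-Michael addition (CSA cat., CH2Cl2, 0 °C) should give the bridged tetrahydrofuran-3-one F1. The C4=C5 bond is then restored by IBX dehydrogenation of the ketone (IBX, DMSO, 65 °C), which can only enolise towards C5, to give 32.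

2. Step 18 (ring closure at C5–C6). Closure of the strained ten-membered ring may be slower than protodemetalation of the alkenylchromium intermediate or intermolecular coupling. The fallback sets out from 9 and 20 and comes back at 31; it exchanges the order of the two C–C couplings, so that the ring is closed at C10–C1 instead. Diol 9 is oxidised at its primary hydroxyl (TEMPO cat., PhI(OAc)2, CH2Cl2) to hydroxy aldehyde F2. Intermolecular Nozaki–Hiyama–Kishi coupling with 20 (CrCl2, NiCl2 cat., DMSO) gives diol F3, and Dess–Martin oxidation gives enone F4. DDQ frees the allylic alcohol F5, and CBr4/PPh3 gives allylic bromide F6. Ozonolysis of the trisubstituted alkene (O3, CH2Cl2, −78 °C; Me2S) gives bromo aldehyde F7. CrCl2 in THF at high dilution then closes the ring by intramolecular allylation of the aldehyde, which allylchromium reagents attack in preference to the C6 ketone, to give macrocyclic hydroxy lactone F8. Acylation with 25 (DMAP, Et3N) returns 31.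

3. Step 15 (zinc allylation). This is a case of double stereodifferentiation: the Felkin–Anh preference of the α-silyloxy aldehyde opposes the aldehyde face that the chair transition state demands, so facial selectivity at C1 may erode. The fallback sets out from 12 and 22 and comes back at 26. The C1 epimer F9 formed in the coupling is separated and esterified with inversion under Mitsunobu conditions (methacrylic acid, PPh3, DIAD, toluene, 0 °C), which gives 26 directly; material of the correct configuration passes through step 16 as planned.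

Further compounds
F1 | step 20 | 4,5-dihydro derivative of 32 (bridged tetrahydrofuran-3-one, H4 cis to the C7 methyl) | C=C(C)C(=O)O[C@@H]1[C@@H](O[Si](CC)(CC)CC)[C@H](C)[C@H]2CC(=O)[C@@](C)(C[C@@H]3OC(=O)C(=C)[C@@H]13)O2
F2 | step 18 | (2R)-2-hydroxy-3-[(2S)-4-{[(4-methoxybenzyl)oxy]methyl}-5-oxo-2,5-dihydrofuran-2-yl]-2-methylpropanal | COc1ccc(COCC2=C[C@H](C[C@@](C)(O)C=O)OC2=O)cc1
F3 | step 18 | coupling product of 20 and F2, C6 carbinol as both epimers | CC(C)=C[C@@H](O[Si](CC)(CC)CC)[C@H](C)/C=C/C(O)[C@](C)(O)C[C@H]1C=C(COCc2ccc(OC)cc2)C(=O)O1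
F4 | step 18 | α′-hydroxy (E)-enone from F3 | CC(C)=C[C@@H](O[Si](CC)(CC)CC)[C@H](C)/C=C/C(=O)[C@](C)(O)C[C@H]1C=C(COCc2ccc(OC)cc2)C(=O)O1
F5 | step 18 | 3-(hydroxymethyl)butenolide from F4 | CC(C)=C[C@@H](O[Si](CC)(CC)CC)[C@H](C)/C=C/C(=O)[C@](C)(O)C[C@H]1C=C(CO)C(=O)O1
F6 | step 18 | 3-(bromomethyl)butenolide from F5 | CC(C)=C[C@@H](O[Si](CC)(CC)CC)[C@H](C)/C=C/C(=O)[C@](C)(O)C[C@H]1C=C(CBr)C(=O)O1
F7 | step 18 | C1 aldehyde from F6 | O=C[C@@H](O[Si](CC)(CC)CC)[C@H](C)/C=C/C(=O)[C@](C)(O)C[C@H]1C=C(CBr)C(=O)O1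
F8 | step 18 | C1 alcohol corresponding to 31 (31 without the methacryloyl group) | O[C@@H]1[C@@H](O[Si](CC)(CC)CC)[C@H](C)/C=C/C(=O)[C@](C)(O)C[C@@H]2OC(=O)C(=C)[C@@H]12
F9 | step 15 | C1 epimer of 24 (1R carbinol) | C=C1C(=O)O[C@@H](C[C@@](C)(O)CO[Si](CC)(CC)CC)[C@@H]1[C@@H](O)[C@@H](O[Si](CC)(CC)CC)[C@H](C)/C=C/I
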